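**Retrosynthetic overview** (benzofuran numbering O1, C2, C3, C3a, C4–C7, C7a; ring A = carbocycle, ring B = lactone)
1. Last bond: O5–CH3. The target is the methyl ether of the vinylogous acid xylerythrin (5-OH), made by acidity-controlled O-methylation.
2. Xylerythrin comes from one-flask unmasking of a hexasubstituted benzene: ring B closes (O1–C2) and loss of water between C3 and the C6 oxygen sets the p-quinone methide. Only C6 is para to C3a, so O5 and O6 need no earlier differentiation.
3. Ring A comes from a Diels–Alder reaction of 3,4-dimethoxy-2,5-diphenylcyclopentadienone with the ynol ether MeO–C≡C–C(OSiMe3)(4-MeOC6H4)CO2Me, then cheletropic extrusion of CO. Bonds C7a–C7 and C3a–C4 form together.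
4. Enabling feature: in ring A the edge C4–C5–C6–C7 carries Ph, O, O, Ph, the same on both halves, so it maps onto a mirror-symmetric dienone (dibenzyl ketone + diethyl oxalate) and the cycloaddition has no regiochemistry. The opposite edge C3a–C7a, shared with ring B, carries O1 and C3 and maps onto the alkyne (aryl glyoxylate + methoxyacetylide).
5. Ring order: sacrificial cyclopentadienone ring, then ring A (benzene, by loss of the one-carbon bridge), then lactone ring B, then the quinone methide.

Key step: step 4

Remark on the chemistry: the target has no stereocentre and no stereogenic double bond, and it is made as the 6-oxo/4'-hydroxy tautomer drawn. All chiral intermediates are racemic and lose their stereocentres before the end. Methyl 2-(4-methoxyphenyl)-2-oxoacetate and 2-chloro-1,1-dimethoxyethane are taken as catalogue compounds.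

**Step 1**
Reactants: 1 1,3-diphenylpropan-2-one; 2 diethyl oxalate
Product: 3 2-hydroxy-3,5-diphenylcyclopent-2-ene-1,4-dione (enol form of 3,5-diphenylcyclopentane-1,2,4-trione; the remaining CH(Ph) centre is racemic and labile)
Conditions: NaOEt (2.2 equiv), EtOH, reflux; then aq. HCl
Reagents that add atoms: none
Why: A double Claisen condensation (intermolecular, then Dieckmann-type ring closure) of the two benzylic CH2 groups of 1 onto both ester carbonyls of 2 should give the trione, driven by formation of the stable enolate of this vinylogous acid.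

**Step 2**
Reactants: 3 2-hydroxy-3,5-diphenylcyclopent-2-ene-1,4-dione
Product: 5 3,4-dimethoxy-2,5-diphenylcyclopenta-2,4-dien-1-one, via monomethyl ether 4 (not isolated)
Conditions: TMSCHN2 (3 equiv), PhMe/MeOH 4:1, 0 °C → rt; AcOH quench
Reagents that add atoms: (trimethylsilyl)diazomethane, C[Si](C)(C)C=[N+]=[N-]
Why: Diazoalkane O-methylation of acidic enols should place the first methyl on the diosphenol-type enol oxygen (oxalate-derived carbon), after which the second CH(Ph) enolises to the cross-conjugated hydroxy-dienone 4 and is methylated in turn; without base or free enolate, C-methylation is not expected.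

**Step 3**
Reactants: 6 2-chloro-1,1-dimethoxyethane; 7 methyl 2-(4-methoxyphenyl)-2-oxoacetate
Product: 10 methyl 4-methoxy-2-(4-methoxyphenyl)-2-(trimethylsilyloxy)but-3-ynoate (racemic), via lithium methoxyacetylide 8 (not isolated), via lithium alkoxide adduct 9 (not isolated)
Conditions: Et2NH, n-BuLi, THF, 0 °C (LiNEt2, 3.0 equiv per 6); 6, 0 °C; 7, −78 °C; TMSCl (excess), −78 °C → rt; chromatography on Et3N-deactivated silica
Reagents that add atoms: chlorotrimethylsilane, C[Si](C)(C)Cl
Why: Twofold elimination and deprotonation of the chloroacetal by LiNEt2 gives the alkoxyacetylide in the flask, which should add to the ketone of the aryl glyoxylate in preference to the ester (1,2-addition of an alkynyllithium); silylation of the tertiary alkoxide blocks Meyer–Schuster rearrangement, and the new quaternary centre is formed racemic and later becomes sp2.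

**Step 4**
Reactants: 5 3,4-dimethoxy-2,5-diphenylcyclopenta-2,4-dien-1-one; 10 methyl 4-methoxy-2-(4-methoxyphenyl)-2-(trimethylsilyloxy)but-3-ynoate
Product: 12 methyl 2-(4-methoxyphenyl)-2-(3,4,6-trimethoxy-2,5-diphenylphenyl)-2-(trimethylsilyloxy)acetate (racemic), via norbornadienone cycloadduct 11 (not isolated)
Conditions: 10 (1.5 equiv), 2,6-lutidine (0.1 equiv), o-C6H4Cl2, 170 °C, sealed tube, Ar
Reagents that add atoms: none
Why: A thermal Diels–Alder reaction between the diene of 5 (C2=C3–C4=C5) and the triple bond of 10 should give the 7-oxonorbornadiene 11, which loses CO by cheletropic extrusion (retro [4+1]) and aromatises at once to 12; the closest known reaction type is the synthesis of hexasubstituted benzenes from tetraphenylcyclopentadienone and alkynes, including heteroatom-substituted ones. Ring A is closed by an intermolecular, suprafacial [4+2] cycloaddition that joins the two phenyl-bearing diene termini to the two alkyne carbons in the same event, after which the one-carbon bridge is expelled. No stereocentre survives: the bridgeheads of 11 become aromatic carbons and the silyloxy-bearing carbon stays racemic. Regioselectivity is not needed, because 5 has a mirror plane through its carbonyl group and both orientations of the unsymmetrical alkyne give the same arene. The step needs chemoselectivity for cycloaddition over dienone dimerisation and ynol ether decomposition: the 2,5-diphenyl groups and the two vinylogous-ester methoxy groups should keep 5 monomeric when hot, the methyl ynol ether has no β-hydrogen for retro-ene loss of an alkene, and irreversible loss of CO pulls the sequence forward.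

**Step 5**
Reactants: 12 methyl 2-(4-methoxyphenyl)-2-(3,4,6-trimethoxy-2,5-diphenylphenyl)-2-(trimethylsilyloxy)acetate
Product: 14 xylerythrin (5-hydroxy-3-(4-hydroxyphenyl)-4,7-diphenylbenzofuran-2,6-dione), via carbinol lactone 13 (not isolated)
Conditions: BBr3 (10 equiv), CH2Cl2, −78 °C → rt; then H2O/THF, rt
Reagents that add atoms: none
Why: BBr3 ether cleavage should remove the four aryl methyl groups and the silyl group, the freed C7a phenol should lactonise onto the neighbouring ester (5-exo-trig acyl substitution) to give 13, and the tertiary benzylic hydroxyl para to the free C6 phenol should be lost as water (1,6-elimination) to give the p-quinone methide, whose carbonyl can only sit on C6.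

**Step 6**
Reactants: 14 xylerythrin
Product: 15 5-methoxy-3-(4-hydroxyphenyl)-4,7-diphenylbenzofuran-2,6-dione (CNP0282683.0, target)
Conditions: TMSCHN2 (1.05 equiv), CH2Cl2/MeOH 9:1, 0 °C
Reagents that add atoms: (trimethylsilyl)diazomethane, C[Si](C)(C)C=[N+]=[N-]
Why: Diazoalkane O-methylation follows acidity, so the 5-hydroxyl (a vinylogous carboxylic acid, the enol of a hydroxy-quinone methide) should take up one equivalent of reagent while the far less acidic 4'-phenol stays free.

**Compound list**
1 | 1,3-diphenylpropan-2-one | O=C(Cc1ccccc1)Cc1ccccc1 | starting material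
2 | diethyl oxalate | CCOC(=O)C(=O)OCC | starting material
3 | 2-hydroxy-3,5-diphenylcyclopent-2-ene-1,4-dione (enol of 3,5-diphenylcyclopentane-1,2,4-trione, racemic) | OC1=C(c2ccccc2)C(=O)C(c2ccccc2)C1=O | intermediate
4 | 3-hydroxy-4-methoxy-2,5-diphenylcyclopenta-2,4-dien-1-one | COC1=C(c2ccccc2)C(=O)C(c2ccccc2)=C1O | intermediate (not isolated)
5 | 3,4-dimethoxy-2,5-diphenylcyclopenta-2,4-dien-1-one | COC1=C(c2ccccc2)C(=O)C(c2ccccc2)=C1OC | intermediate
6 | 2-chloro-1,1-dimethoxyethane | COC(CCl)OC | starting material
7 | methyl 2-(4-methoxyphenyl)-2-oxoacetate | COC(=O)C(=O)c1ccc(OC)cc1 | starting material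
8 | lithium methoxyacetylide | COC#C[Li] | intermediate (not isolated)
9 | lithium alkoxide of methyl 2-hydroxy-4-methoxy-2-(4-methoxyphenyl)but-3-ynoate (racemic) | COC#CC(O[Li])(C(=O)OC)c1ccc(OC)cc1 | intermediate (not isolated)
10 | methyl 4-methoxy-2-(4-methoxyphenyl)-2-(trimethylsilyloxy)but-3-ynoate (racemic) | COC#CC(O[Si](C)(C)C)(C(=O)OC)c1ccc(OC)cc1 | intermediate
11 | methyl 2-(4-methoxyphenyl)-2-(3,5,6-trimethoxy-7-oxo-1,4-diphenylbicyclo[2.2.1]hepta-2,5-dien-2-yl)-2-(trimethylsilyloxy)acetate (mixture of diastereomers) | O=C1C2(c3ccccc3)C(OC)=C(OC)C1(c1ccccc1)C(C(O[Si](C)(C)C)(C(=O)OC)c1ccc(OC)cc1)=C2OC | intermediate (not isolated)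
12 | methyl 2-(4-methoxyphenyl)-2-(3,4,6-trimethoxy-2,5-diphenylphenyl)-2-(trimethylsilyloxy)acetate (racemic) | COC(=O)C(O[Si](C)(C)C)(c1ccc(OC)cc1)c1c(OC)c(-c2ccccc2)c(OC)c(OC)c1-c1ccccc1 | intermediate
13 | 3,5,6-trihydroxy-3-(4-hydroxyphenyl)-4,7-diphenylbenzofuran-2(3H)-one (racemic) | O=C1Oc2c(-c3ccccc3)c(O)c(O)c(-c3ccccc3)c2C1(O)c1ccc(O)cc1 | intermediate (not isolated)
14 | xylerythrin, 5-hydroxy-3-(4-hydroxyphenyl)-4,7-diphenylbenzofuran-2,6-dione | OC1=C(c2ccccc2)C2=C(c3ccc(O)cc3)C(=O)OC2=C(c2ccccc2)C1=O | intermediate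
15 | 5-methoxy-3-(4-hydroxyphenyl)-4,7-diphenylbenzofuran-2,6-dione | COC1=C(c2ccccc2)C2=C(c3ccc(O)cc3)C(=O)OC2=C(c2ccccc2)C1=O | target

**Step count**
Total steps: 6. Longest linear sequence: 5 steps (steps 1, 2, 4, 5, 6); step 3 is the second branch.

**Steps most likely to fail**

Step 4. The ynol ether may oligomerise or rearrange at the temperature that this hindered, electron-rich pairing needs, so that the dienophile is used up before it cycloadds. The fallback sets out from 7 and comes back at 14; it carries the C7a oxygen through the same cycloaddition as boron. Addition of ethynylmagnesium bromide to 7 (THF, −78 °C) and silylation in the same flask (TMSCl, imidazole) should give methyl 2-(4-methoxyphenyl)-2-(trimethylsilyloxy)but-3-ynoate F1. Deprotonation with LDA at −78 °C, trapping with 2-isopropoxy-4,4,5,5-tetramethyl-1,3,2-dioxaborolane and HCl in Et2O should give methyl 2-(4-methoxyphenyl)-4-(4,4,5,5-tetramethyl-1,3,2-dioxaborolan-2-yl)-2-(trimethylsilyloxy)but-3-ynoate F2, a thermally robust dienophile of a class known to react with cyclopentadienones. Heating F2 with 5 (o-C6H4Cl2, 180–200 °C) should pass through methyl 2-[5,6-dimethoxy-7-oxo-1,4-diphenyl-3-(4,4,5,5-tetramethyl-1,3,2-dioxaborolan-2-yl)bicyclo[2.2.1]hepta-2,5-dien-2-yl]-2-(4-methoxyphenyl)-2-(trimethylsilyloxy)acetate F3 (not isolated) and, after loss of CO, give methyl 2-[3,4-dimethoxy-2,5-diphenyl-6-(4,4,5,5-tetramethyl-1,3,2-dioxaborolan-2-yl)phenyl]-2-(4-methoxyphenyl)-2-(trimethylsilyloxy)acetate F4. Oxidation (H2O2, aq. NaOH, THF) should turn C–B into C–O and hydrolyse the ester and silyl ether to the salt of 2-hydroxy-2-(6-hydroxy-3,4-dimethoxy-2,5-diphenylphenyl)-2-(4-methoxyphenyl)acetic acid F5 (not isolated). Acidification should lactonise it to 3-hydroxy-5,6-dimethoxy-3-(4-methoxyphenyl)-4,7-diphenylbenzofuran-2(3H)-one F6. BBr3 (CH2Cl2, −78 °C → rt, then water) should then cleave the three methyl ethers to 13, which dehydrates to 14.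

Step 5. The silyloxy carbon may ionise while ring B is still open, and the cation may then close by Friedel–Crafts attack on the ortho position of the neighbouring phenyl ring (fluorene formation); the doubly flanked methyl ethers may also be cleaved incompletely. The fallback sets out from 12 and comes back at 14; it is a cation-free, nucleophilic demethylation. NaSEt (excess) in DMF at 130 °C should remove the methyl groups of the four aryl ethers and of the ester by SN2 attack at carbon and take off the silyl group. Acidification (aq. HCl) should give 2-hydroxy-2-(4-hydroxyphenyl)-2-(3,4,6-trihydroxy-2,5-diphenylphenyl)acetic acid F7 (not isolated), which closes to the carbinol lactone 13 and loses water to 14 (warm AcOH if needed).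

Step 2. Site selectivity among the three enolisable oxygens may be poor: methylation at the oxygen of the former ketone carbonyl of 1 would destroy the symmetry that the key step relies on. The fallback sets out from 2 and comes back at 12; it replaces the carbonyl bridge by a sulfonyl bridge, which has no enolisable oxygen. A Claisen-type double condensation of commercial dibenzyl sulfone with 2 (NaOEt, EtOH) should give 3,4-dihydroxy-2,5-diphenylthiophene 1,1-dioxide F8, in which only the two oxalate-derived oxygens can be alkylated. Me2SO4/K2CO3 in acetone should give 3,4-dimethoxy-2,5-diphenylthiophene 1,1-dioxide F9. Heating F9 with 10 (o-C6H4Cl2, 180 °C) should give, through methyl 2-(4-methoxyphenyl)-2-(3,5,6-trimethoxy-7,7-dioxo-1,4-diphenyl-7-thiabicyclo[2.2.1]hepta-2,5-dien-2-yl)-2-(trimethylsilyloxy)acetate F10 (not isolated) and cheletropic loss of SO2, the same arene 12.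

**Further compounds**
F1 | step 4 | methyl 2-(4-methoxyphenyl)-2-(trimethylsilyloxy)but-3-ynoate | C#CC(O[Si](C)(C)C)(C(=O)OC)c1ccc(OC)cc1
F2 | step 4 | methyl 2-(4-methoxyphenyl)-4-(4,4,5,5-tetramethyl-1,3,2-dioxaborolan-2-yl)-2-(trimethylsilyloxy)but-3-ynoate | CC1(C)OB(OC1(C)C)C#CC(O[Si](C)(C)C)(C(=O)OC)c1ccc(OC)cc1
F3 | step 4 | methyl 2-[5,6-dimethoxy-7-oxo-1,4-diphenyl-3-(4,4,5,5-tetramethyl-1,3,2-dioxaborolan-2-yl)bicyclo[2.2.1]hepta-2,5-dien-2-yl]-2-(4-methoxyphenyl)-2-(trimethylsilyloxy)acetate | O=C1C2(c3ccccc3)C(OC)=C(OC)C1(c1ccccc1)C(C(O[Si](C)(C)C)(C(=O)OC)c1ccc(OC)cc1)=C2B1OC(C)(C)C(C)(C)O1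
F4 | step 4 | methyl 2-[3,4-dimethoxy-2,5-diphenyl-6-(4,4,5,5-tetramethyl-1,3,2-dioxaborolan-2-yl)phenyl]-2-(4-methoxyphenyl)-2-(trimethylsilyloxy)acetate | COC(=O)C(O[Si](C)(C)C)(c1ccc(OC)cc1)c1c(B2OC(C)(C)C(C)(C)O2)c(-c2ccccc2)c(OC)c(OC)c1-c1ccccc1
F5 | step 4 | 2-hydroxy-2-(6-hydroxy-3,4-dimethoxy-2,5-diphenylphenyl)-2-(4-methoxyphenyl)acetic acid | OC(=O)C(O)(c1ccc(OC)cc1)c1c(O)c(-c2ccccc2)c(OC)c(OC)c1-c1ccccc1
F6 | step 4 | 3-hydroxy-5,6-dimethoxy-3-(4-methoxyphenyl)-4,7-diphenylbenzofuran-2(3H)-one | COc1ccc(cc1)C1(O)C(=O)Oc2c(-c3ccccc3)c(OC)c(OC)c(-c3ccccc3)c21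
F7 | step 5 | 2-hydroxy-2-(4-hydroxyphenyl)-2-(3,4,6-trihydroxy-2,5-diphenylphenyl)acetic acid | OC(=O)C(O)(c1ccc(O)cc1)c1c(O)c(-c2ccccc2)c(O)c(O)c1-c1ccccc1
F8 | step 2 | 3,4-dihydroxy-2,5-diphenylthiophene 1,1-dioxide | OC1=C(c2ccccc2)S(=O)(=O)C(c2ccccc2)=C1O
F9 | step 2 | 3,4-dimethoxy-2,5-diphenylthiophene 1,1-dioxide | COC1=C(c2ccccc2)S(=O)(=O)C(c2ccccc2)=C1OC
F10 | step 2 | methyl 2-(4-methoxyphenyl)-2-(3,5,6-trimethoxy-7,7-dioxo-1,4-diphenyl-7-thiabicyclo[2.2.1]hepta-2,5-dien-2-yl)-2-(trimethylsilyloxy)acetate | O=S1(=O)C2(c3ccccc3)C(OC)=C(OC)C1(c1ccccc1)C(C(O[Si](C)(C)C)(C(=O)OC)c1ccc(OC)cc1)=C2OC
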